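**Retrosynthetic overview**
1. 16-epi-Luffarin L ⇐ its bis-PMB ether; the butenolide is the only ring built, and it is built last, by O-acylation/intramolecular Wittig of an α-hydroxy ketone with Ph3P=C=C=O.
2. α-Hydroxy ketone ⇐ Weinreb amide + PMBOCH2Li ⇐ (R)-α-hydroxy ester.
3. C14–C15 bond: Z-alkenylmagnesium + methyl (R)-glycidate (copper-catalysed epoxide opening; C16 comes from the chiral pool).
4. C12–C13 bond and the Z-trisubstituted C13=C14 olefin: copper-catalysed anti-carbomagnesiation of propargyl alcohol by the homodrimenyl Grignard reagent, iodine quench.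
5. Rings A and B are taken intact from (+)-sclareolide (E1 lactone opening to the Δ8(9) ester, reduction, bromination).

Assumption: atom labels follow the drimane/luffarin skeleton (C13′ and C17′ are the two CH2OH carbons, C16 the lactone carbinol carbon); compounds are written in neutral worked-up form, and the catalogue reagents 1, 5, 11, 16, 17 and 21 are taken as commercial.

**Route**

Step 1
Reactants: 1 (+)-sclareolide
Product: 2 methyl Δ8(9)-homodrimenoate (tetrasubstituted-olefin methyl ester)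
Conditions: conc. H2SO4, MeOH, 65 °C; minor Δ7 and exocyclic isomers removed on AgNO3-impregnated SiO2
Reagents that add atoms: methanol, CO
Why: Acid-promoted E1 opening of the tertiary lactone C–O bond with Fischer esterification, where reversible protonation funnels the olefin to the thermodynamically preferred tetrasubstituted Δ8(9) position while C5 and C10 are untouched.

Step 2
Reactants: 2 methyl Δ8(9)-homodrimenoate
Product: 3 Δ8(9)-homodrimenol (primary homoallylic alcohol)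
Conditions: LiAlH4, Et2O, 0 °C
Reagents that add atoms: none
Why: Hydride reduction of the ester to the primary alcohol; the tetrasubstituted alkene is inert.

Step 3
Reactants: 3 Δ8(9)-homodrimenol
Product: 4 Δ8(9)-homodrimenyl bromide
Conditions: CBr4, PPh3, NaHCO3, CH2Cl2, 0 °C
Reagents that add atoms: tetrabromomethane, BrC(Br)(Br)Br
Why: Appel bromination under buffered, non-acidic conditions, which avoids acid-induced cyclisation of the alcohol onto C8.

Step 4
Reactants: 4 Δ8(9)-homodrimenyl bromide; 5 prop-2-yn-1-ol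
Product: 9 (Z)-3-iodo-2-(homodrimenyl)prop-2-en-1-ol, via homodrimenyl Grignard reagent 6 (not isolated), via bromomagnesium propargyl alkoxide 7 (not isolated), via cyclic alkenylmagnesium alkoxide 8 (not isolated)
Conditions: 4, Mg, THF, 40 °C; separately 5 (1.5 equiv), EtMgBr (1.5 equiv), THF, 0 °C; combine, CuI (15 mol %), THF/Et2O, −10 °C to rt; then I2, −30 °C
Reagents that add atoms: iodine (I2), [I][I]
Why: Copper-catalysed alkoxide-directed anti-carbomagnesiation (Duboudin reaction) puts the alkyl group on the internal alkyne carbon and magnesium on the terminal carbon cis to CH2O in a five-membered chelate, and iodinolysis with retention fixes the C13=C14 geometry (CH2OH cis to the future C15).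

Step 5
Reactants: 9 (Z)-iodoallylic alcohol
Product: 10 (Z)-iodoalkene PMB ether
Conditions: NaH, 4-methoxybenzyl chloride, Bu4NI (cat.), THF/DMF, 0 °C to rt
Reagents that add atoms: 4-methoxybenzyl chloride, COc1ccc(CCl)cc1
Why: Williamson etherification; the PMB ether survives the organolithium and Grignard steps and is removed oxidatively at the end.

Step 6
Reactants: 10 (Z)-iodoalkene PMB ether; 11 methyl (R)-glycidate
Product: 14 (2R,4Z)-α-hydroxy methyl ester, via Z-alkenyllithium 12 (not isolated), via Z-alkenylmagnesium bromide 13 (not isolated)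
Conditions: t-BuLi (2.1 equiv), Et2O, −78 °C; MgBr2·OEt2; CuI (10 mol %), 11 (1.5 equiv), THF, −78 to −40 °C
Reagents that add atoms: none
Why: Iodine–lithium exchange and transmetalation proceed with retention of olefin geometry, and copper-catalysed SN2 opening of the epoxide at its CH2 carbon leaves the glycidate stereocentre untouched, so C16 is (R).

Step 7
Reactants: 14 (2R,4Z)-α-hydroxy methyl ester
Product: 15 (2R,4Z)-α-hydroxy Weinreb amide
Conditions: MeNH(OMe)·HCl, i-PrMgCl (4 equiv), THF, −20 to 0 °C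
Reagents that add atoms: N,O-dimethylhydroxylamine hydrochloride, CNOC.Cl
Why: Weinreb amide formation by aminolysis of the ester with the magnesium amide; the adjacent magnesium alkoxide protects C16–H from enolisation.

Step 8
Reactants: 16 tributyl(iodomethyl)stannane; 17 4-methoxybenzyl alcohol
Product: 18 tributyl(PMB-oxymethyl)stannane
Conditions: NaH, THF/DMF, 0 °C to rt
Reagents that add atoms: none
Why: Williamson SN2 displacement of the primary α-stannyl iodide by the alkoxide.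

Step 9
Reactants: 15 (2R,4Z)-α-hydroxy Weinreb amide; 18 tributyl(PMB-oxymethyl)stannane
Product: 20 (3R,5Z)-α-hydroxy-α′-PMB-oxy ketone, via PMB-oxymethyllithium 19 (not isolated)
Conditions: 18 (3 equiv), n-BuLi (3 equiv), THF, −78 °C, 10 min; then 15, −78 to −40 °C
Reagents that add atoms: none
Why: Tin–lithium exchange gives the α-alkoxymethyllithium, whose addition to the Weinreb amide stops at the chelated tetrahedral intermediate (Weinreb ketone synthesis); the first equivalent only deprotonates the hydroxyl, which keeps C16 from enolising.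

Step 10
Reactants: 20 (3R,5Z)-α-hydroxy-α′-PMB-oxy ketone; 21 (triphenylphosphoranylidene)ketene
Product: 23 (5R)-bis-PMB butenolide, via acyl ylide ester 22 (not isolated)
Conditions: toluene, 90 °C
Reagents that add atoms: none
Why: The C16 hydroxyl adds to the ketene ylide (Bestmann ylide) to give an ester ylide that closes the butenolide by intramolecular Wittig reaction on the adjacent ketone; no bond to C16 is broken, so it stays (R).

Step 11
Reactants: 23 (5R)-bis-PMB butenolide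
Product: 24 16-epi-luffarin L
Conditions: DDQ (2.6 equiv), CH2Cl2/pH 7 phosphate buffer (10:1), 0 °C
Reagents that add atoms: none
Why: Oxidative cleavage of both PMB ethers (benzylic hydride abstraction, hydrolysis of the hemiacetal) under neutral conditions that spare the butenolide, the allylic alcohols and both alkenes.

**Compound list**

1 | (+)-sclareolide, (3aR,5aS,9aS,9bR)-3a,6,6,9a-tetramethyldecahydronaphtho[2,1-b]furan-2(1H)-one | C[C@]12OC(=O)C[C@@H]1[C@@]1(C)CCCC(C)(C)[C@@H]1CC2 | starting material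
2 | methyl 2-[(4aS,8aS)-2,5,5,8a-tetramethyl-3,4,4a,5,6,7,8,8a-octahydronaphthalen-1-yl]acetate | CC1=C(CC(=O)OC)[C@@]2(C)CCCC(C)(C)[C@@H]2CC1 | intermediate
3 | 2-[(4aS,8aS)-2,5,5,8a-tetramethyl-3,4,4a,5,6,7,8,8a-octahydronaphthalen-1-yl]ethan-1-ol | CC1=C(CCO)[C@@]2(C)CCCC(C)(C)[C@@H]2CC1 | intermediate
4 | (4aS,8aS)-1-(2-bromoethyl)-2,5,5,8a-tetramethyl-3,4,4a,5,6,7,8,8a-octahydronaphthalene | CC1=C(CCBr)[C@@]2(C)CCCC(C)(C)[C@@H]2CC1 | intermediate
5 | prop-2-yn-1-ol (propargyl alcohol) | C#CCO | starting material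
6 | bromo{2-[(4aS,8aS)-2,5,5,8a-tetramethyl-3,4,4a,5,6,7,8,8a-octahydronaphthalen-1-yl]ethyl}magnesium | CC1=C(CC[Mg]Br)[C@@]2(C)CCCC(C)(C)[C@@H]2CC1 | intermediate
7 | bromomagnesium prop-2-yn-1-olate | C#CCO[Mg]Br | intermediate
8 | cyclic alkenylmagnesium alkoxide (five-membered C=CH–Mg–O–CH2 chelate; the ring sp2 carbon remote from Mg carries the 2-[(4aS,8aS)-2,5,5,8a-tetramethyl-3,4,4a,5,6,7,8,8a-octahydronaphthalen-1-yl]ethyl group) | CC1=C(CCC3=C[Mg]OC3)[C@@]2(C)CCCC(C)(C)[C@@H]2CC1 | intermediate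
9 | (2Z)-3-iodo-2-{2-[(4aS,8aS)-2,5,5,8a-tetramethyl-3,4,4a,5,6,7,8,8a-octahydronaphthalen-1-yl]ethyl}prop-2-en-1-ol | CC1=C(CC/C(=C/I)CO)[C@@]2(C)CCCC(C)(C)[C@@H]2CC1 | intermediate
10 | (4aS,8aS)-1-[(3Z)-4-iodo-3-{[(4-methoxyphenyl)methoxy]methyl}but-3-en-1-yl]-2,5,5,8a-tetramethyl-3,4,4a,5,6,7,8,8a-octahydronaphthalene | CC1=C(CC/C(=C/I)COCc3ccc(OC)cc3)[C@@]2(C)CCCC(C)(C)[C@@H]2CC1 | intermediate
11 | methyl (2R)-oxirane-2-carboxylate (methyl (R)-glycidate) | COC(=O)[C@H]1CO1 | starting material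
12 | [(1Z)-2-{[(4-methoxyphenyl)methoxy]methyl}-4-[(4aS,8aS)-2,5,5,8a-tetramethyl-3,4,4a,5,6,7,8,8a-octahydronaphthalen-1-yl]but-1-en-1-yl]lithium | CC1=C(CC/C(=C/[Li])COCc3ccc(OC)cc3)[C@@]2(C)CCCC(C)(C)[C@@H]2CC1 | intermediate
13 | bromo[(1Z)-2-{[(4-methoxyphenyl)methoxy]methyl}-4-[(4aS,8aS)-2,5,5,8a-tetramethyl-3,4,4a,5,6,7,8,8a-octahydronaphthalen-1-yl]but-1-en-1-yl]magnesium | CC1=C(CC/C(=C/[Mg]Br)COCc3ccc(OC)cc3)[C@@]2(C)CCCC(C)(C)[C@@H]2CC1 | intermediate
14 | methyl (2R,4Z)-2-hydroxy-5-{[(4-methoxyphenyl)methoxy]methyl}-7-[(4aS,8aS)-2,5,5,8a-tetramethyl-3,4,4a,5,6,7,8,8a-octahydronaphthalen-1-yl]hept-4-enoate | CC1=C(CC/C(=C/C[C@@H](O)C(=O)OC)COCc3ccc(OC)cc3)[C@@]2(C)CCCC(C)(C)[C@@H]2CC1 | intermediate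
15 | (2R,4Z)-2-hydroxy-N-methoxy-5-{[(4-methoxyphenyl)methoxy]methyl}-N-methyl-7-[(4aS,8aS)-2,5,5,8a-tetramethyl-3,4,4a,5,6,7,8,8a-octahydronaphthalen-1-yl]hept-4-enamide | CC1=C(CC/C(=C/C[C@@H](O)C(=O)N(C)OC)COCc3ccc(OC)cc3)[C@@]2(C)CCCC(C)(C)[C@@H]2CC1 | intermediate
16 | tributyl(iodomethyl)stannane | CCCC[Sn](CCCC)(CCCC)CI | starting material
17 | (4-methoxyphenyl)methanol (4-methoxybenzyl alcohol) | COc1ccc(CO)cc1 | starting material
18 | tributyl{[(4-methoxyphenyl)methoxy]methyl}stannane | CCCC[Sn](CCCC)(CCCC)COCc1ccc(OC)cc1 | intermediate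
19 | {[(4-methoxyphenyl)methoxy]methyl}lithium | [Li]COCc1ccc(OC)cc1 | intermediate
20 | (3R,5Z)-3-hydroxy-1-[(4-methoxyphenyl)methoxy]-6-{[(4-methoxyphenyl)methoxy]methyl}-8-[(4aS,8aS)-2,5,5,8a-tetramethyl-3,4,4a,5,6,7,8,8a-octahydronaphthalen-1-yl]oct-5-en-2-one | CC1=C(CC/C(=C/C[C@@H](O)C(=O)COCc3ccc(OC)cc3)COCc4ccc(OC)cc4)[C@@]2(C)CCCC(C)(C)[C@@H]2CC1 | intermediate
21 | (triphenyl-λ5-phosphanylidene)ethenone (Bestmann ylide, Ph3P=C=C=O) | O=C=C=P(c1ccccc1)(c1ccccc1)c1ccccc1 | starting material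
22 | (3R,5Z)-1-[(4-methoxyphenyl)methoxy]-6-{[(4-methoxyphenyl)methoxy]methyl}-2-oxo-8-[(4aS,8aS)-2,5,5,8a-tetramethyl-3,4,4a,5,6,7,8,8a-octahydronaphthalen-1-yl]oct-5-en-3-yl (triphenyl-λ5-phosphanylidene)acetate | CC1=C(CC/C(=C/C[C@@H](OC(=O)C=P(c5ccccc5)(c5ccccc5)c5ccccc5)C(=O)COCc3ccc(OC)cc3)COCc4ccc(OC)cc4)[C@@]2(C)CCCC(C)(C)[C@@H]2CC1 | intermediate
23 | (5R)-4-{[(4-methoxyphenyl)methoxy]methyl}-5-[(2Z)-3-{[(4-methoxyphenyl)methoxy]methyl}-5-[(4aS,8aS)-2,5,5,8a-tetramethyl-3,4,4a,5,6,7,8,8a-octahydronaphthalen-1-yl]pent-2-en-1-yl]furan-2(5H)-one | CC1=C(CC/C(=C/C[C@H]3OC(=O)C=C3COCc4ccc(OC)cc4)COCc5ccc(OC)cc5)[C@@]2(C)CCCC(C)(C)[C@@H]2CC1 | intermediate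
24 | 16-epi-luffarin L, (5R)-4-(hydroxymethyl)-5-[(2Z)-3-(hydroxymethyl)-5-[(4aS,8aS)-2,5,5,8a-tetramethyl-3,4,4a,5,6,7,8,8a-octahydronaphthalen-1-yl]pent-2-en-1-yl]furan-2(5H)-one | CC1=C(CC/C(=C/C[C@H]2OC(=O)C=C2CO)CO)[C@@]2(C)CCCC(C)(C)[C@@H]2CC1 | target

**Step count and risks**

Total steps: 11. Longest linear sequence: 10 (steps 1–7 and 9–11 from sclareolide 1; step 8 is a one-step side branch).

Most likely to fail:

Step 1 (the E1 opening may give too much Δ7/exocyclic olefin or relactonise). The fallback sets out from 1 and comes back at 3. LiAlH4 in THF reduces 1 to the diol (1R,2R,4aS,8aS)-1-(2-hydroxyethyl)-2,5,5,8a-tetramethyldecahydronaphthalen-2-ol F1. Ac2O/pyridine at 0 °C acetylates only the primary hydroxyl to give 2-[(1R,2R,4aS,8aS)-2-hydroxy-2,5,5,8a-tetramethyldecahydronaphthalen-1-yl]ethyl acetate F2. Catalytic iodine in refluxing benzene then dehydrates the tertiary alcohol and equilibrates the olefin isomers to the tetrasubstituted 2-[(4aS,8aS)-2,5,5,8a-tetramethyl-3,4,4a,5,6,7,8,8a-octahydronaphthalen-1-yl]ethyl acetate F3; the acetate blocks cyclic ether formation and no lactone can re-form. K2CO3 in MeOH releases 3.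

Step 4 (anti-carbomagnesiation with a bulky Grignard reagent used as the limiting component may stall or give protonated/Wurtz products). The fallback sets out from 6 and comes back at 10, replacing alkyne carbometalation by carbonyl olefination. Reagent 6 is added to N-methoxy-N-methyl-2-[(4-methoxyphenyl)methoxy]acetamide (THF, 0 °C) to give the α-alkoxy ketone 1-[(4-methoxyphenyl)methoxy]-4-[(4aS,8aS)-2,5,5,8a-tetramethyl-3,4,4a,5,6,7,8,8a-octahydronaphthalen-1-yl]butan-2-one F4. Wittig iodomethylenation under Stork–Zhao conditions ((iodomethyl)triphenylphosphonium iodide, NaN(SiMe3)2, THF/DMPU, −78 °C) then gives 10 directly, relying on the known preference of α-alkoxy ketones to place the alkoxymethyl group cis to the ylide substituent.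

Step 10 (the α-ketol may epimerise at C16 or undergo ketol shift on heating with the ylide). The fallback sets out from 14 and comes back at 24, avoiding the hydroxy ketone altogether. Ac2O/pyridine/DMAP converts 14 into methyl (2R,4Z)-2-acetoxy-5-{[(4-methoxyphenyl)methoxy]methyl}-7-[(4aS,8aS)-2,5,5,8a-tetramethyl-3,4,4a,5,6,7,8,8a-octahydronaphthalen-1-yl]hept-4-enoate F5. Dieckmann cyclisation (LiN(SiMe3)2, THF, −78 °C) gives the tetronic acid (5R)-4-hydroxy-5-[(2Z)-3-{[(4-methoxyphenyl)methoxy]methyl}-5-[(4aS,8aS)-2,5,5,8a-tetramethyl-3,4,4a,5,6,7,8,8a-octahydronaphthalen-1-yl]pent-2-en-1-yl]furan-2(5H)-one F6. Tf2O/i-Pr2NEt at −78 °C gives the corresponding 4-trifluoromethanesulfonyloxy butenolide F7. Stille hydroxymethylation with (tributylstannyl)methanol (Pd(PPh3)4, LiCl, dioxane, 90 °C) gives the (5R)-4-(hydroxymethyl) butenolide mono-PMB ether F8, and DDQ removes the remaining PMB group to give 24.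

**Further compounds**

F1 | step 1 | (1R,2R,4aS,8aS)-1-(2-hydroxyethyl)-2,5,5,8a-tetramethyldecahydronaphthalen-2-ol | OCC[C@@H]1[C@@]2(C)CCCC(C)(C)[C@@H]2CC[C@@]1(C)O
F2 | step 1 | 2-[(1R,2R,4aS,8aS)-2-hydroxy-2,5,5,8a-tetramethyldecahydronaphthalen-1-yl]ethyl acetate | CC(=O)OCC[C@@H]1[C@@]2(C)CCCC(C)(C)[C@@H]2CC[C@@]1(C)O
F3 | step 1 | 2-[(4aS,8aS)-2,5,5,8a-tetramethyl-3,4,4a,5,6,7,8,8a-octahydronaphthalen-1-yl]ethyl acetate | CC1=C(CCOC(C)=O)[C@@]2(C)CCCC(C)(C)[C@@H]2CC1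
F4 | step 4 | 1-[(4-methoxyphenyl)methoxy]-4-[(4aS,8aS)-2,5,5,8a-tetramethyl-3,4,4a,5,6,7,8,8a-octahydronaphthalen-1-yl]butan-2-one | CC1=C(CCC(=O)COCc3ccc(OC)cc3)[C@@]2(C)CCCC(C)(C)[C@@H]2CC1
F5 | step 10 | methyl (2R,4Z)-2-acetoxy-5-{[(4-methoxyphenyl)methoxy]methyl}-7-[(4aS,8aS)-2,5,5,8a-tetramethyl-3,4,4a,5,6,7,8,8a-octahydronaphthalen-1-yl]hept-4-enoate | CC1=C(CC/C(=C/C[C@@H](OC(C)=O)C(=O)OC)COCc3ccc(OC)cc3)[C@@]2(C)CCCC(C)(C)[C@@H]2CC1
F6 | step 10 | (5R)-4-hydroxy-5-[(2Z)-3-{[(4-methoxyphenyl)methoxy]methyl}-5-[(4aS,8aS)-2,5,5,8a-tetramethyl-3,4,4a,5,6,7,8,8a-octahydronaphthalen-1-yl]pent-2-en-1-yl]furan-2(5H)-one | CC1=C(CC/C(=C/C[C@H]3OC(=O)C=C3O)COCc4ccc(OC)cc4)[C@@]2(C)CCCC(C)(C)[C@@H]2CC1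
F7 | step 10 | (2R)-2-[(2Z)-3-{[(4-methoxyphenyl)methoxy]methyl}-5-[(4aS,8aS)-2,5,5,8a-tetramethyl-3,4,4a,5,6,7,8,8a-octahydronaphthalen-1-yl]pent-2-en-1-yl]-5-oxo-2,5-dihydrofuran-3-yl trifluoromethanesulfonate | CC1=C(CC/C(=C/C[C@H]3OC(=O)C=C3OS(=O)(=O)C(F)(F)F)COCc4ccc(OC)cc4)[C@@]2(C)CCCC(C)(C)[C@@H]2CC1
F8 | step 10 | (5R)-4-(hydroxymethyl)-5-[(2Z)-3-{[(4-methoxyphenyl)methoxy]methyl}-5-[(4aS,8aS)-2,5,5,8a-tetramethyl-3,4,4a,5,6,7,8,8a-octahydronaphthalen-1-yl]pent-2-en-1-yl]furan-2(5H)-one | CC1=C(CC/C(=C/C[C@H]3OC(=O)C=C3CO)COCc4ccc(OC)cc4)[C@@]2(C)CCCC(C)(C)[C@@H]2CC1
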